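The bibenzyl is cut at the CH2–CH2 bridge between ring A (the central methoxy/hydroxy ring carrying the 4-hydroxybenzyl ring B) and ring C (the 2-hydroxyphenyl ring). The key step exploits the ring C phenol oxygen, which is ortho to the ring carbon bearing the bridge: in o-cresol the phenoxide permits lateral metalation of the neighbouring methyl group, and the O,C-dianion attacks the benzylic chloride of the A/B fragment at carbon. One operation forms the bridge and delivers the free ring C phenol without protecting groups. The electrophile is a tri-O-methyl benzyl chloride; a final thiolate demethylation, self-limiting at one methyl per ring, unveils the target.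

Key step: step 3

Remark on the chemistry: the target has no stereocentre and no other stereogenic element; it is achiral, so no step needs stereocontrol.

Step 1
Reactants: 1 (3,5-dimethoxyphenyl)methanol; 2 4-methoxybenzyl chloride
Product: 4 {3,5-dimethoxy-4-[(4-methoxyphenyl)methyl]phenyl}methanol, via lithium (4-lithio-3,5-dimethoxyphenyl)methanolate 3 (not isolated)
Conditions: n-BuLi (2.2 equiv), TMEDA, THF, 0 °C → rt; CuI (10 mol %), then 2 (1.1 equiv), −78 °C → rt; H2O quench
Reagents that add atoms: none
Why: Directed ortho-metalation: after O-deprotonation the second equivalent of n-BuLi removes the proton at C4, the only position flanked by two methoxy groups, and the aryllithium (copper-catalysed SN2 benzylation) displaces chloride from 2, while the lithium alkoxide is too poor a nucleophile in THF to compete.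

Step 2
Reactants: 4 {3,5-dimethoxy-4-[(4-methoxyphenyl)methyl]phenyl}methanol
Product: 5 5-(chloromethyl)-1,3-dimethoxy-2-[(4-methoxyphenyl)methyl]benzene
Conditions: SOCl2 (1.2 equiv), cat. DMF, CH2Cl2, 0 °C → rt
Reagents that add atoms: thionyl chloride, O=S(Cl)Cl
Why: Chlorodehydroxylation of a primary benzylic alcohol via its chlorosulfite; the aryl methyl ethers and the diarylmethane are inert, and the chloride is preferred to the bromide because it resists halogen–metal exchange in step 3.

Step 3
Reactants: 5 5-(chloromethyl)-1,3-dimethoxy-2-[(4-methoxyphenyl)methyl]benzene; 6 o-cresol (2-methylphenol)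
Product: 8 2-(2-{3,5-dimethoxy-4-[(4-methoxyphenyl)methyl]phenyl}ethyl)phenol, via dipotassium 2-(methanidyl)phenolate (O,C-dimetalated o-cresol) 7 (not isolated)
Conditions: 6 (3 equiv), n-BuLi/t-BuOK (5.8 equiv each), heptane, reflux; then THF, −78 °C, slow addition of 5 (1 equiv), −78 °C → rt; aq HCl
Reagents that add atoms: none
Why: The LICKOR superbase (n-BuLi/t-BuOK) deprotonates the OH and then, assisted by the ortho phenoxide, the adjacent methyl group of 6 (lateral metalation), giving the O,C-dianion 7; its benzylic carbanion, far more basic and nucleophilic than the phenoxide oxygen, displaces chloride from the primary benzylic carbon of 5 by SN2 and so forms the CH2–CH2 bridge, and acidic work-up returns the untouched ring C phenol. The closest known reaction type is the C-alkylation of dimetalated cresols with primary alkyl and allyl halides. No ring is closed and no stereocentre is formed. The step needs C- over O-alkylation, secured by the large basicity gap between the two anionic sites, and substitution over proton transfer from the diarylmethane CH2 of 5 or electron-transfer homocoupling, for which the chloride leaving group, −78 °C and slow addition of 5 to an excess of cheap 7 are chosen. The three methyl ethers and the diarylmethane of 5 are inert to the carbanion under these conditions.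

Step 4
Reactants: 8 2-(2-{3,5-dimethoxy-4-[(4-methoxyphenyl)methyl]phenyl}ethyl)phenol
Product: 9 5-[2-(2-hydroxyphenyl)ethyl]-2-[(4-hydroxyphenyl)methyl]-3-methoxyphenol
Conditions: NaSEt (8 equiv), DMF, reflux (ca. 150 °C), N2; aq HCl
Reagents that add atoms: none
Why: SN2 O-demethylation of aryl methyl ethers by thiolate should stop at one methyl per ring, because ring B has only one and on ring A the phenoxide formed in the first cleavage makes the second (expulsion of a dianion) much slower; the two ring A methoxy groups are symmetry-equivalent, so only one product can form.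

Compound list
1 | (3,5-dimethoxyphenyl)methanol | COc1cc(CO)cc(OC)c1 | starting material
2 | 4-methoxybenzyl chloride | COc1ccc(CCl)cc1 | starting material
3 | lithium (4-lithio-3,5-dimethoxyphenyl)methanolate (formed in situ) | [Li]c1c(OC)cc(CO[Li])cc1OC | intermediate
4 | {3,5-dimethoxy-4-[(4-methoxyphenyl)methyl]phenyl}methanol | COc1cc(CO)cc(OC)c1Cc1ccc(OC)cc1 | intermediate
5 | 5-(chloromethyl)-1,3-dimethoxy-2-[(4-methoxyphenyl)methyl]benzene | COc1cc(CCl)cc(OC)c1Cc1ccc(OC)cc1 | intermediate
6 | o-cresol (2-methylphenol) | Cc1ccccc1O | starting material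
7 | dipotassium 2-(methanidyl)phenolate, the O,C-dimetalated o-cresol (formed in situ; mixed Li/K aggregate, written as the dipotassium salt) | [K+].[K+].[CH2-]c1ccccc1[O-] | intermediate
8 | 2-(2-{3,5-dimethoxy-4-[(4-methoxyphenyl)methyl]phenyl}ethyl)phenol | COc1cc(CCc2ccccc2O)cc(OC)c1Cc1ccc(OC)cc1 | intermediate
9 | 5-[2-(2-hydroxyphenyl)ethyl]-2-[(4-hydroxyphenyl)methyl]-3-methoxyphenol (achiral) | COc1cc(CCc2ccccc2O)cc(O)c1Cc1ccc(O)cc1 | target

Total step count: 4
Longest linear sequence: 4 steps (1 → 4 → 5 → 8 → 9)

Steps most likely to fail

Step 3 (key step). Electron transfer or halogen–metal exchange between the carbanion and the benzylic chloride could divert the coupling into homodimers. Proton transfer from the diarylmethane CH2 could quench the carbanion, and dimetalation of o-cresol could be incomplete. The fallback makes the bridge by olefination and sets out from 5. Heating 5 with PPh3 in toluene should give {[3,5-dimethoxy-4-(4-methoxybenzyl)phenyl]methyl}triphenylphosphonium chloride F1. Its ylide (KOtBu, 2.2 equiv, THF, 0 °C → rt) in a Wittig reaction with salicylaldehyde (O=Cc1ccccc1O, phenoxide tolerated) should give 2-{2-[3,5-dimethoxy-4-(4-methoxybenzyl)phenyl]ethenyl}phenol F2 as an E/Z mixture. Hydrogenation (H2, 1 atm, Pd/C, EtOAc) saturates the alkene without touching the diarylmethane and comes back to the route at 8.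

Step 4. The ring B ether may not cleave fully before the second ring A methyl begins to be lost (over-demethylation), or cleavage may stall. The fallback carries ring B as a benzyl ether, so that thiolate only has to perform the self-limiting ring A cleavage; it sets out from 1.
- The step 1 procedure with 4-(benzyloxy)benzyl chloride (ClCc1ccc(OCc2ccccc2)cc1) in place of 2 should give {4-[4-(benzyloxy)benzyl]-3,5-dimethoxyphenyl}methanol F3.
- SOCl2 as in step 2 should give 2-[4-(benzyloxy)benzyl]-5-(chloromethyl)-1,3-dimethoxybenzene F4.
- Coupling with 7 as in step 3 should give 2-(2-{4-[4-(benzyloxy)benzyl]-3,5-dimethoxyphenyl}ethyl)phenol F5.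
- Hydrogenolysis (H2, Pd/C, EtOAc/EtOH) should give 2-{2-[4-(4-hydroxybenzyl)-3,5-dimethoxyphenyl]ethyl}phenol F6.
- NaSEt (DMF, 130–150 °C) then removes one of the two equivalent ring A methyls and the sequence arrives at 9.

Step 1. Metalation could occur partly at C2 (alkoxide-directed) instead of C4, and the aryllithium could be lost to Wurtz-type coupling or the alkoxide to O-benzylation. The fallback makes the aryl–CH2 bond by Negishi coupling, with the position fixed by a bromide, and sets out from 2. Zinc insertion (Zn dust, LiCl, THF, rt) should give (4-methoxybenzyl)zinc chloride F7. This is coupled with commercially available (4-bromo-3,5-dimethoxyphenyl)methanol (COc1cc(CO)cc(OC)c1Br) under Pd(OAc)2/SPhos (THF, rt → 50 °C, slow addition of the zinc reagent, which tolerates the free hydroxyl) and comes back to the route at 4.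

Further compounds
F1 | step 3 | {[3,5-dimethoxy-4-(4-methoxybenzyl)phenyl]methyl}triphenylphosphonium chloride | COc1ccc(Cc2c(OC)cc(C[P+](c3ccccc3)(c3ccccc3)c3ccccc3)cc2OC)cc1.[Cl-]
F2 | step 3 | 2-{2-[3,5-dimethoxy-4-(4-methoxybenzyl)phenyl]ethenyl}phenol (E/Z mixture) | COc1ccc(Cc2c(OC)cc(C=Cc3ccccc3O)cc2OC)cc1
F3 | step 4 | {4-[4-(benzyloxy)benzyl]-3,5-dimethoxyphenyl}methanol | COc1cc(CO)cc(OC)c1Cc1ccc(OCc2ccccc2)cc1
F4 | step 4 | 2-[4-(benzyloxy)benzyl]-5-(chloromethyl)-1,3-dimethoxybenzene | COc1cc(CCl)cc(OC)c1Cc1ccc(OCc2ccccc2)cc1
F5 | step 4 | 2-(2-{4-[4-(benzyloxy)benzyl]-3,5-dimethoxyphenyl}ethyl)phenol | COc1cc(CCc2ccccc2O)cc(OC)c1Cc1ccc(OCc2ccccc2)cc1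
F6 | step 4 | 2-{2-[4-(4-hydroxybenzyl)-3,5-dimethoxyphenyl]ethyl}phenol | COc1cc(CCc2ccccc2O)cc(OC)c1Cc1ccc(O)cc1
F7 | step 1 | (4-methoxybenzyl)zinc chloride | COc1ccc(C[Zn]Cl)cc1
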